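**Retrosynthetic overview**
1. The target is (1R,3S)-1,3-bis(2,4,5-trimethoxyphenyl)butan-1-ol. Both benzene rings are bought intact, so no ring is formed in the route.
2. The C2–H and C3–H bonds come last: the saturated chain arises from the (1R,2Z)-allylic alcohol by hydroxyl-directed hydrogenation, which relays C1 to C3.
3. The allylic alcohol is cut at two bonds at once, aryl–C3 and C1–C2, into 2,4,5-trimethoxybenzaldehyde, propyne and a 2,4,5-trimethoxyphenylzinc reagent (enantioselective Ni-catalysed three-component coupling).
4. Enabling feature: C2–C3–C4 is a propyne unit. Its CH end (C2) is bonded to a carbinol carbon (C1, an aldehyde carbon) and its inner carbon (C3) carries an aryl ring, a 1,3-oxygen/aryl pattern across a former C≡C bond. Both rings are the same 2,4,5-trimethoxyphenyl group, available as aldehyde and as bromide.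

Key step: step 2

Remark: the target is read from the SMILES as the (1R,3S) isomer. Which antipode of the phosphoramidite ligand gives Re-face addition in step 2 cannot be predicted with certainty and is to be fixed by a two-run screen with MTPA ester analysis of 7.

**Step 1**
Reactants: 1 1-bromo-2,4,5-trimethoxybenzene
Product: 3 (2,4,5-trimethoxyphenyl)zinc chloride, via (2,4,5-trimethoxyphenyl)magnesium bromide 2 (not isolated)
Conditions: Mg turnings, I2 (cat.), THF, 40 °C; then ZnCl2 (1.0 equiv), THF, 0 °C to rt; titrated and used as THF solution
Reagents that add atoms: zinc chloride, Cl[Zn]Cl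
Why: Grignard formation by magnesium insertion followed by Mg-to-Zn transmetalation is standard, and the arylzinc chloride is chosen because it should not add to an aldehyde on its own but transmetalates readily to nickel(II).

**Step 2**
Reactants: 3 (2,4,5-trimethoxyphenyl)zinc chloride, 4 2,4,5-trimethoxybenzaldehyde, 5 propyne
Product: 7 (1R,2Z)-1,3-bis(2,4,5-trimethoxyphenyl)but-2-en-1-ol, via chlorozinc alkoxide of the allylic alcohol 6 (not isolated)
Conditions: Ni(cod)2 (10 mol %), SPINOL-derived spiro phosphoramidite (SIPHOS type, 12 mol %), 3 (1.5 equiv), THF/toluene, 0 °C, slow addition of 4 and 5 (3 equiv, THF solution); then H2O, 0 °C; Et3N-deactivated silica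
Reagents that add atoms: none
Why: Proposed new method: Ni(0)–L* should bind 4 and 5 and undergo oxidative cyclisation to a five-membered oxanickelacyclopentene in which the alkyne CH carbon (future C2) is bonded to the new carbinol carbon C1 and the methyl-bearing carbon (future C3) to nickel; zinc reagent 3, held at the nickel-bound oxygen, then transfers its aryl group to nickel, and C(sp2)–C(sp2) reductive elimination forms the aryl–C3 bond and releases alkoxide 6 and Ni(0). The closest known reaction type is the nickel-catalysed alkylative three-component coupling of aldehydes, alkynes and organozincs, whose enantioselective form with spiro phosphoramidite ligands is established for dimethylzinc and internal aryl alkynes; new here are aryl transfer and a terminal alkyne under asymmetric control, which is reasonable because an aryl group has no β-hydrogen and transmetalates from zinc at least as readily as methyl. No ring of the product is closed; the only ring is the transient nickelacycle, formed by oxidative cyclisation and opened again by the reductive elimination. C1 is set in the oxidative cyclisation by the chiral ligand (Re-face attack on the aldehyde gives R), and the Z geometry, which stores the configuration of C3 for step 3, follows from cis delivery of the carbinol carbon and the aryl group across the alkyne. The step needs regioselectivity (C–C bond at the alkyne CH), secured by the H versus CH3 size difference in the metallacycle, and chemoselectivity against direct aryl addition to the aldehyde and against alkyne oligomerisation, secured by the low carbonyl reactivity of an arylzinc chloride and by slow addition of 4 and 5.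

**Step 3**
Reactants: 7 (1R,2Z)-1,3-bis(2,4,5-trimethoxyphenyl)but-2-en-1-ol
Product: 8 (1R,3S)-1,3-bis(2,4,5-trimethoxyphenyl)butan-1-ol
Conditions: [Rh(nbd)(dppb)]BF4 (5 mol %), H2 (50 bar), CH2Cl2, 25 °C; filtration through basic alumina
Reagents that add atoms: none
Why: In this hydroxyl-directed homogeneous hydrogenation the cationic rhodium should bind the carbinol oxygen and the alkene, and because A(1,3) strain with the Z-aryl group holds C1–H in the alkene plane, hydrogen is delivered to the face syn to OH, which turns the (1R,2Z) alcohol into the (1R,3S) product, while the high pressure suppresses isomerisation to the ketone.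

**Compound list**
1 | 1-bromo-2,4,5-trimethoxybenzene | COc1cc(OC)c(Br)cc1OC | starting material
2 | (2,4,5-trimethoxyphenyl)magnesium bromide | COc1cc(OC)c([Mg]Br)cc1OC | intermediate
3 | (2,4,5-trimethoxyphenyl)zinc chloride | COc1cc(OC)c([Zn]Cl)cc1OC | intermediate
4 | 2,4,5-trimethoxybenzaldehyde | COc1cc(OC)c(C=O)cc1OC | starting material
5 | propyne | CC#C | starting material
6 | chlorozinc (1R,2Z)-1,3-bis(2,4,5-trimethoxyphenyl)but-2-en-1-olate | COc1cc(OC)c([C@H](O[Zn]Cl)/C=C(/C)c2cc(OC)c(OC)cc2OC)cc1OC | intermediate
7 | (1R,2Z)-1,3-bis(2,4,5-trimethoxyphenyl)but-2-en-1-ol | COc1cc(OC)c([C@H](O)/C=C(/C)c2cc(OC)c(OC)cc2OC)cc1OC | intermediate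
8 | (1R,3S)-1,3-bis(2,4,5-trimethoxyphenyl)butan-1-ol | COc1cc(OC)c([C@H](O)C[C@H](C)c2cc(OC)c(OC)cc2OC)cc1OC | target

Total step count: 3
Longest linear sequence: 3 steps (1 → 3 → 7 → 8)

**Steps most likely to fail**

Step 2 (Proposed new method). Direct aryl transfer from zinc to the aldehyde or oligomerisation of propyne may outrun the oxidative cyclisation. Enantiofacial discrimination may be poor because the alkyne substituent next to nickel is only a methyl group, and regiocontrol may erode for the same reason. The doubly activated allylic alcohol may also ionise during isolation. The fallback uses known chemistry and makes the same aryl–C3 bond by conjugate arylation; it sets out from arylzinc 3 (with Grignard reagent 2 for the boron partner) and comes back at 8. Arylzinc 3 is acylated with (E)-but-2-enoyl chloride under Pd(PPh3)4 catalysis in THF at 0 °C (Negishi acylation) to give (E)-1-(2,4,5-trimethoxyphenyl)but-2-en-1-one F1. Grignard reagent 2 is treated with B(OMe)3 at −78 °C and hydrolysed with aqueous HCl to give (2,4,5-trimethoxyphenyl)boronic acid F2. Hayashi–Miyaura 1,4-addition of F2 to F1 with [Rh(OH)((R)-binap)]2 in dioxane/H2O at 35 °C should give (S)-1,3-bis(2,4,5-trimethoxyphenyl)butan-1-one F3; (R)-BINAP is expected from the usual facial model for (E)-enones and is to be confirmed. Corey–Bakshi–Shibata reduction of F3 with (S)-Me-CBS and BH3·SMe2 in THF at −20 °C, expected to give the R carbinol with the aryl group as the large substituent, returns to the route at 8.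

Step 3. Hydrogen delivery may not be fully controlled by the hydroxyl group (poor facial selectivity). Redox isomerisation of the allylic alcohol to the saturated ketone, inhibition of the cationic catalyst by η6-binding of the electron-rich arenes, and ionisation or hydrogenolysis of the benzylic C–O bond are further risks. The fallback replaces substrate control by catalyst control at both centres; it sets out from 7 and comes back at 8, and it also tolerates a low ee in 7. MnO2 in CH2Cl2 oxidises 7 to (Z)-1,3-bis(2,4,5-trimethoxyphenyl)but-2-en-1-one F4. Copper hydride asymmetric conjugate reduction (Cu(OAc)2, DTBM-SEGPHOS antipode matched to the Z alkene, silane, t-BuOH, toluene) should give the (S)-ketone F3. Corey–Bakshi–Shibata reduction as in the first fallback then gives 8.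

Step 1. Magnesium insertion into the electron-rich bromide may be sluggish, and Wurtz-type homocoupling or incomplete transmetalation may lower the titre. The fallback generates the carbanion by halogen–metal exchange instead of insertion; it sets out from 1 and comes back at 3. Treatment of 1 with n-BuLi in THF at −78 °C gives (2,4,5-trimethoxyphenyl)lithium F5, which is transmetalated with ZnCl2 (−78 °C to rt) to 3.

**Further compounds**
F1 | step 2 | (E)-1-(2,4,5-trimethoxyphenyl)but-2-en-1-one | COc1cc(OC)c(C(=O)/C=C/C)cc1OC
F2 | step 2 | (2,4,5-trimethoxyphenyl)boronic acid | COc1cc(OC)c(B(O)O)cc1OC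
F3 | step 2 | (S)-1,3-bis(2,4,5-trimethoxyphenyl)butan-1-one | COc1cc(OC)c(C(=O)C[C@H](C)c2cc(OC)c(OC)cc2OC)cc1OC
F4 | step 3 | (Z)-1,3-bis(2,4,5-trimethoxyphenyl)but-2-en-1-one | COc1cc(OC)c(C(=O)/C=C(/C)c2cc(OC)c(OC)cc2OC)cc1OC
F5 | step 1 | (2,4,5-trimethoxyphenyl)lithium | COc1cc(OC)c([Li])cc1OC
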